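**Strategy.** The enal is cut by a retro-aldol condensation into two C20 15-oxolabd-8(17)-en-19-oates. The left one is oxidised imbricatolic acid. The right one is its 5-epimer, whose cis A′/B′ fusion (H-5′ and CH3-20′ on the same face) is the feature the key step exploits. Ring B′ (C5′–C10′) is made first by a Diels–Alder reaction of a citronellol-derived enal. The key step then closes ring A′ (C1′–C2′–C3′–C4′–C5′–C10′) by Pd-catalysed intramolecular allylic alkylation of a β-keto ester tethered to C10′, forming C4′–C5′ with overall retention and setting C5′ and the quaternary C4′ in one operation. Its precursor is a monocyclic cis-1,4-diacetoxycyclohex-2-ene.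

Key step: step 8

Remark 1: labdane numbering is used, primed for the right-hand unit; β is the face of CH3-20 (CH3-20′), α the opposite face; TMSE = 2-(trimethylsilyl)ethyl, TBS = tert-butyldimethylsilyl.
Remark 2: imbricatolic acid (21) is taken as a purchasable natural product.
Remark 3: the antipode of the oxazaborolidinium catalyst in step 4 is the one assigned from the formyl C–H···O model and is to be confirmed on 8; the other antipode is equally available.

Step 1
Reactants: 1 ethyl 2-methyl-3-oxobutanoate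
Product: 2 2-(trimethylsilyl)ethyl 2-methyl-3-oxobutanoate
Conditions: Me3SiCH2CH2OH, DMAP (cat.), toluene, reflux (−EtOH)
Reagents that add atoms: 2-(trimethylsilyl)ethanol, C[Si](C)(C)CCO
Why: DMAP-catalysed transesterification of an enolisable β-keto ester is driven by distilling out ethanol; no stereocentre is set (C2 is configurationally labile).

Step 2
Reactants: 3 (S)-citronellol
Product: 4 (S)-citronellol TBS ether
Conditions: TBSCl, imidazole, DMF, rt
Reagents that add atoms: tert-butyldimethylsilyl chloride, CC(C)(C)[Si](C)(C)Cl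
Why: Standard silylation of a primary alcohol; the future C13′ stereocentre is untouched.

Step 3
Reactants: 4 (S)-citronellol TBS ether
Product: 6 (2E,6S)-8-[(tert-butyldimethylsilyl)oxy]-2,6-dimethyloct-2-enal, via allylic alcohol 5 (not isolated)
Conditions: SeO2 (cat.), t-BuOOH, CH2Cl2, rt; then MnO2, CH2Cl2, rt
Reagents that add atoms: tert-butyl hydroperoxide, CC(C)(C)OO
Why: Sharpless–Umbreit allylic oxidation (ene reaction, then [2,3]-shift) attacks the methyl group trans to the chain, which fixes the E geometry, and MnO2 takes the allylic alcohol on to the enal.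

Step 4
Reactants: 6 (2E,6S)-8-[(tert-butyldimethylsilyl)oxy]-2,6-dimethyloct-2-enal; 7 (1E,3E)-buta-1,3-diene-1,4-diyl diacetate
Product: 8 ring-B′ cycloadduct (cis-1,4-diacetoxycyclohex-2-ene carbaldehyde: on C10′ CH3 β and CHO α; C9′ chain β; C5′-OAc and C8′-OAc α)
Conditions: (R)-o-tolyl-CBS oxazaborolidine·HNTf2 (20 mol %), CH2Cl2, −78 to −40 °C
Reagents that add atoms: none
Why: Catalytic enantioselective Diels–Alder reaction with a Corey oxazaborolidinium Lewis acid: suprafacial addition keeps the C9′ chain cis to CH3-20′ (E-enal) and the two acetoxy groups cis (E,E-diene), the endo-formyl transition state puts both acetates cis to CHO, and the catalyst-shielded enal face fixes the absolute sense of C5′, C8′, C9′ and C10′ independently of the remote C13′ centre.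

Step 5
Reactants: 8 ring-B′ cycloadduct; 2 2-(trimethylsilyl)ethyl 2-methyl-3-oxobutanoate
Product: 9 δ-hydroxy-β-keto ester (C1′ carbinol)
Conditions: 2, LDA (2.1 equiv), THF, −78 to 0 °C; then 8, −78 °C; AcOH
Reagents that add atoms: none
Why: Weiler dianion aldol: the γ-carbon of the dianion of 2 adds to the hindered aldehyde faster than to the acetates at −78 °C; the new carbinol centre (C1′) and the labile C4′ are not controlled and are erased in steps 6 and 8.

Step 6
Reactants: 9 δ-hydroxy-β-keto ester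
Product: 11 E-enone β-keto ester, via mesylate 10 (not isolated)
Conditions: MsCl, Et3N, CH2Cl2, 0 °C; then DBU, rt
Reagents that add atoms: none
Why: Mesylation and base-induced β-elimination (E1cB) of the β-mesyloxy ketone give the conjugated E-enone, the geometry that avoids strain against the quaternary C10′.

Step 7
Reactants: 11 E-enone β-keto ester
Product: 12 saturated β-keto ester (cyclisation precursor)
Conditions: [(Ph3P)CuH]6, wet PhH/THF, rt
Reagents that add atoms: none
Why: Stryker conjugate reduction (copper hydride 1,4-addition) reduces the enone selectively and leaves the isolated C6′=C7′ bond, the allylic acetates and the esters untouched; no stereocentre is set.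

Step 8
Reactants: 12 saturated β-keto ester
Product: 13 TMSE 8α-acetoxy-15-(TBS-oxy)-3-oxo-17-nor-5β-labd-6-en-19-oate (A′/B′ cis)
Conditions: NaH (1.1 equiv), THF, 0 °C; then Pd(PPh3)4 (10 mol %), 50 °C
Reagents that add atoms: none
Why: Pd(0) ionises the C5′ acetate with inversion to a π-allyl complex (C5′–C6′–C7′) with Pd on the β-face, and the sodium enolate of the tethered β-keto ester attacks C5′ anti to Pd, i.e. with overall retention (intramolecular Tsuji–Trost allylic alkylation is the closest known reaction type). Ring A′ closes in a 6-(enolendo)-exo mode at the allyl terminus C5′; attack at C7′ would need a bridged eight-membered ring, and ionisation of the C8′ acetate offers only seven-membered closures and is reversible. C5′ is controlled by the substrate: the tether hangs from the α-face of C10′, so only the α-face of C5′ is in reach and the fusion must be cis (H-5′ and CH3-20′ both β). C4′ is controlled by the enolate: the chelated sodium enolate holds the ester syn to the enolate oxygen and CH3 syn to C2′, and in the chair-like closure this places CO2R equatorial on the β-face and CH3 axial on the α-face. The step needs C- over O-allylation and ring closure before β-hydride elimination; reversible O-allylation funnels to the C-product, and the soft stabilised nucleophile on a short tether secures the rest.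

Step 9
Reactants: 13 A′/B′-cis 3-keto ester
Product: 14 C2′=C3′ enol triflate
Conditions: KHMDS, THF, −78 °C; then PhNTf2
Reagents that add atoms: N-phenylbis(trifluoromethanesulfonimide), O=S(=O)(N(c1ccccc1)S(=O)(=O)C(F)(F)F)C(F)(F)F
Why: C4′ is quaternary, so the ketone can only enolise towards C2′ and O-sulfonylation of the potassium enolate gives a single enol triflate.

Step 10
Reactants: 14 enol triflate
Product: 15 TMSE 8α-acetoxy-15-(TBS-oxy)-17-nor-5β-labdan-19-oate
Conditions: H2 (1 atm), PtO2, NaHCO3, EtOAc, rt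
Reagents that add atoms: none
Why: Hydrogenation over Adams catalyst cleaves the enol triflate C–O bond and saturates both C2′=C3′ and C6′=C7′ (deoxygenation of a ketone via its enol triflate), with NaHCO3 trapping the triflic acid; no stereocentre is created.

Step 11
Reactants: 15 8α-acetate
Product: 16 8α-alcohol
Conditions: K2CO3 (cat.), MeOH, rt
Reagents that add atoms: none
Why: Base-catalysed methanolysis removes the secondary acetate, while the ester on the quaternary C4′ is too hindered to transesterify.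

Step 12
Reactants: 16 8α-alcohol
Product: 17 8-ketone
Conditions: Dess–Martin periodinane, CH2Cl2, rt
Reagents that add atoms: none
Why: Dess–Martin oxidation of the secondary alcohol is neutral and does not epimerise C9′.

Step 13
Reactants: 17 8-ketone
Product: 18 TMSE 15-(TBS-oxy)-5β-labd-8(17)-en-19-oate
Conditions: Zn, CH2Br2, TiCl4, THF/CH2Cl2, 0 °C to rt
Reagents that add atoms: dibromomethane, BrCBr
Why: Lombardo–Takai methylenation is non-basic, so the α-stereocentre C9′ is not epimerised, and it does not touch the hindered ester.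

Step 14
Reactants: 18 TBS ether
Product: 19 TMSE 15-hydroxy-5β-labd-8(17)-en-19-oate
Conditions: HF·pyridine, pyridine/THF, 0 °C to rt
Reagents that add atoms: none
Why: Buffered HF·pyridine cleaves the primary TBS ether but not the TMSE ester and does not isomerise the exocyclic alkene.

Step 15
Reactants: 19 primary alcohol
Product: 20 TMSE 15-oxo-5β-labd-8(17)-en-19-oate (right-half aldehyde)
Conditions: Dess–Martin periodinane, CH2Cl2, rt
Reagents that add atoms: none
Why: Dess–Martin oxidation stops at the aldehyde and does not affect the β-stereocentre C13′.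

Step 16
Reactants: 21 imbricatolic acid
Product: 22 (13S)-15-oxolabd-8(17)-en-19-oic acid
Conditions: Dess–Martin periodinane, CH2Cl2, rt
Reagents that add atoms: none
Why: Dess–Martin oxidation of the primary alcohol tolerates the free carboxylic acid and the exocyclic alkene.

Step 17
Reactants: 22 (13S)-15-oxolabd-8(17)-en-19-oic acid
Product: 23 TMSE (13S)-15-oxolabd-8(17)-en-19-oate (left-half aldehyde)
Conditions: Cl3CC(=NH)OCH2CH2SiMe3, toluene, 100 °C
Reagents that add atoms: 2-(trimethylsilyl)ethyl 2,2,2-trichloroacetimidate, C[Si](C)(C)CCOC(=N)C(Cl)(Cl)Cl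
Why: Promoter-free imidate esterification (the acid protonates the imidate, then carboxylate O-alkylation) works at the carboxylate oxygen and is therefore insensitive to the hindrance at C4.

Step 18
Reactants: 23 left-half aldehyde; 20 right-half aldehyde
Product: 26 bis-TMSE ester of the target enal, via imine 24 (not isolated), via hydroxy imine 25 (not isolated)
Conditions: c-C6H11NH2, 4 Å MS, Et2O, rt; LDA, THF, −78 °C; then 20, −78 to −20 °C; aq. oxalic acid, THF, rt
Reagents that add atoms: none
Why: Wittig directed aldol condensation: the lithiated N-cyclohexyl imine of 23 is the only enolate present, so it adds to aldehyde 20 without scrambling of donor and acceptor, and acid hydrolysis with dehydration gives the thermodynamically preferred E-2-alkyl-2-enal (CHO trans to the C14′ chain).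

Step 19
Reactants: 26 bis-TMSE ester
Product: 27 target diacid CNP0229303.1
Conditions: TBAF, THF, 0 °C to rt; aq. NH4Cl
Reagents that add atoms: none
Why: Fluoride attacks silicon and both esters fragment to carboxylate, ethene and Me3SiF, a cleavage that is independent of the steric shielding of C4 and C4′ and spares the enal and the exocyclic alkenes.

**Compound list**

1 | ethyl 2-methyl-3-oxobutanoate | CCOC(=O)C(C)C(C)=O | starting material
2 | 2-(trimethylsilyl)ethyl 2-methyl-3-oxobutanoate | CC(=O)C(C)C(=O)OCC[Si](C)(C)C | intermediate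
3 | (S)-citronellol, (3S)-3,7-dimethyloct-6-en-1-ol | OCC[C@@H](C)CCC=C(C)C | starting material
4 | tert-butyl{[(3S)-3,7-dimethyloct-6-en-1-yl]oxy}dimethylsilane | CC(C)(C)[Si](C)(C)OCC[C@@H](C)CCC=C(C)C | intermediate
5 | (2E,6S)-8-[(tert-butyldimethylsilyl)oxy]-2,6-dimethyloct-2-en-1-ol | CC(C)(C)[Si](C)(C)OCC[C@@H](C)CC/C=C(\C)CO | intermediate
6 | (2E,6S)-8-[(tert-butyldimethylsilyl)oxy]-2,6-dimethyloct-2-enal | CC(C)(C)[Si](C)(C)OCC[C@@H](C)CC/C=C(\C)C=O | intermediate
7 | (1E,3E)-buta-1,3-diene-1,4-diyl diacetate | CC(=O)O/C=C/C=C/OC(C)=O | starting material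
8 | 6-formyl-6-methyl-5-[(3S)-5-(TBS-oxy)-3-methylpentyl]cyclohex-2-ene-1,4-diyl diacetate; ring B′: CHO (future C1′) and both OAc (C5′, C8′) α, CH3-20′ and the C9′ chain β | CC(C)(C)[Si](C)(C)OCC[C@@H](C)CC[C@H]1[C@H](OC(C)=O)C=C[C@H](OC(C)=O)[C@]1(C)C=O | intermediate
9 | as 8, with CHO replaced by CH(OH)CH2C(=O)CH(CH3)CO2TMSE (C1′ and C4′ epimer mixture) | CC(C)(C)[Si](C)(C)OCC[C@@H](C)CC[C@H]1[C@H](OC(C)=O)C=C[C@H](OC(C)=O)[C@]1(C)C(O)CC(=O)C(C)C(=O)OCC[Si](C)(C)C | intermediate
10 | C1′ methanesulfonate of 9 | CC(C)(C)[Si](C)(C)OCC[C@@H](C)CC[C@H]1[C@H](OC(C)=O)C=C[C@H](OC(C)=O)[C@]1(C)C(OS(C)(=O)=O)CC(=O)C(C)C(=O)OCC[Si](C)(C)C | intermediate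
11 | as 8, with CHO replaced by (E)-CH=CH–C(=O)CH(CH3)CO2TMSE | CC(C)(C)[Si](C)(C)OCC[C@@H](C)CC[C@H]1[C@H](OC(C)=O)C=C[C@H](OC(C)=O)[C@]1(C)/C=C/C(=O)C(C)C(=O)OCC[Si](C)(C)C | intermediate
12 | as 8, with CHO replaced by CH2CH2C(=O)CH(CH3)CO2TMSE | CC(C)(C)[Si](C)(C)OCC[C@@H](C)CC[C@H]1[C@H](OC(C)=O)C=C[C@H](OC(C)=O)[C@]1(C)CCC(=O)C(C)C(=O)OCC[Si](C)(C)C | intermediate
13 | TMSE (13S)-8α-acetoxy-15-(TBS-oxy)-3-oxo-17-nor-5β-labd-6-en-19-oate; A′/B′ cis (5β-H, 10β-CH3), 9α-H, 4α-CH3, 4β-CO2TMSE | CC(C)(C)[Si](C)(C)OCC[C@@H](C)CC[C@H]1[C@H](OC(C)=O)C=C[C@H]2[C@]1(C)CCC(=O)[C@]2(C)C(=O)OCC[Si](C)(C)C | intermediate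
14 | TMSE (13S)-8α-acetoxy-15-(TBS-oxy)-3-(trifluoromethylsulfonyloxy)-17-nor-5β-labda-2,6-dien-19-oate | CC(C)(C)[Si](C)(C)OCC[C@@H](C)CC[C@H]1[C@H](OC(C)=O)C=C[C@H]2[C@]1(C)CC=C(OS(=O)(=O)C(F)(F)F)[C@]2(C)C(=O)OCC[Si](C)(C)C | intermediate
15 | TMSE (13S)-8α-acetoxy-15-(TBS-oxy)-17-nor-5β-labdan-19-oate | CC(C)(C)[Si](C)(C)OCC[C@@H](C)CC[C@H]1[C@H](OC(C)=O)CC[C@H]2[C@]1(C)CCC[C@]2(C)C(=O)OCC[Si](C)(C)C | intermediate
16 | TMSE (13S)-8α-hydroxy-15-(TBS-oxy)-17-nor-5β-labdan-19-oate | CC(C)(C)[Si](C)(C)OCC[C@@H](C)CC[C@H]1[C@H](O)CC[C@H]2[C@]1(C)CCC[C@]2(C)C(=O)OCC[Si](C)(C)C | intermediate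
17 | TMSE (13S)-15-(TBS-oxy)-8-oxo-17-nor-5β-labdan-19-oate | CC(C)(C)[Si](C)(C)OCC[C@@H](C)CC[C@H]1C(=O)CC[C@H]2[C@]1(C)CCC[C@]2(C)C(=O)OCC[Si](C)(C)C | intermediate
18 | TMSE (13S)-15-(TBS-oxy)-5β-labd-8(17)-en-19-oate | CC(C)(C)[Si](C)(C)OCC[C@@H](C)CC[C@H]1C(=C)CC[C@H]2[C@]1(C)CCC[C@]2(C)C(=O)OCC[Si](C)(C)C | intermediate
19 | TMSE (13S)-15-hydroxy-5β-labd-8(17)-en-19-oate | OCC[C@@H](C)CC[C@H]1C(=C)CC[C@H]2[C@]1(C)CCC[C@]2(C)C(=O)OCC[Si](C)(C)C | intermediate
20 | TMSE (13S)-15-oxo-5β-labd-8(17)-en-19-oate (4S,5S,9S,10R) | O=CC[C@@H](C)CC[C@H]1C(=C)CC[C@H]2[C@]1(C)CCC[C@]2(C)C(=O)OCC[Si](C)(C)C | intermediate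
21 | imbricatolic acid, (13S)-15-hydroxylabd-8(17)-en-19-oic acid (4S,5R,9S,10R) | C=C1CC[C@@H]2[C@](C)(CCC[C@]2(C)C(=O)O)[C@H]1CC[C@H](C)CCO | starting material
22 | (13S)-15-oxolabd-8(17)-en-19-oic acid | C=C1CC[C@@H]2[C@](C)(CCC[C@]2(C)C(=O)O)[C@H]1CC[C@H](C)CC=O | intermediate
23 | TMSE (13S)-15-oxolabd-8(17)-en-19-oate | C=C1CC[C@@H]2[C@](C)(CCC[C@]2(C)C(=O)OCC[Si](C)(C)C)[C@H]1CC[C@H](C)CC=O | intermediate
24 | N-cyclohexyl imine of 23 | C=C1CC[C@@H]2[C@](C)(CCC[C@]2(C)C(=O)OCC[Si](C)(C)C)[C@H]1CC[C@H](C)CC=NC1CCCCC1 | intermediate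
25 | β-hydroxy imine from 24 and 20 (new C14 and C15′ centres uncontrolled) | C=C1CC[C@@H]2[C@](C)(CCC[C@]2(C)C(=O)OCC[Si](C)(C)C)[C@H]1CC[C@H](C)C(C=NC1CCCCC1)C(O)C[C@@H](C)CC[C@H]1C(=C)CC[C@H]2[C@]1(C)CCC[C@]2(C)C(=O)OCC[Si](C)(C)C | intermediate
26 | bis-TMSE ester of the target (E-enal) | C=C1CC[C@@H]2[C@](C)(CCC[C@]2(C)C(=O)OCC[Si](C)(C)C)[C@H]1CC[C@H](C)/C(C=O)=C\C[C@@H](C)CC[C@H]1C(=C)CC[C@H]2[C@]1(C)CCC[C@]2(C)C(=O)OCC[Si](C)(C)C | intermediate
27 | CNP0229303.1; left unit 4S,5R,9S,10R,13S (A/B trans), right unit 4′S,5′S,9′S,10′R,13′S (A′/B′ cis), E-enal | C=C1CC[C@@H]2[C@](C)(CCC[C@]2(C)C(=O)O)[C@H]1CC[C@H](C)/C(C=O)=C\C[C@@H](C)CC[C@H]1C(=C)CC[C@H]2[C@]1(C)CCC[C@]2(C)C(=O)O | target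

**Total step count:** 19. **Longest linear sequence:** 16 steps (3 to 27: steps 2–15, 18, 19).

**Steps most likely to fail**

Step 4. The trisubstituted enal may react too slowly with the weakly donating bis-acetoxy diene, so that acid-induced decay of the diene or loss of endo and facial control takes over. The fallback sets out from 6 and moves the C8′ oxygen to a later C–H oxidation. Cycloaddition of 6 with the more reactive (E)-buta-1,3-dien-1-yl acetate under the same catalysis should give the ortho/endo 5′-monoacetate cycloadduct F1. SeO2/t-BuOOH should hydroxylate the only unhindered allylic methylene (C8′) to the allylic alcohol F2 (epimer mixture), and Dess–Martin oxidation gives the 5′-acetoxy enone F3. Luche reduction (NaBH4, CeCl3, MeOH, with the aldehyde masked in situ) should deliver hydride anti to the C9′ chain to give the 8′β-alcohol F4. Mitsunobu inversion with acetic acid (PPh3, DIAD) comes back to the route at 8.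

Step 8. Ionisation next to the quaternary C10′ may be slow, so that β-hydride elimination to the cyclohexadiene or re-ionisation of the remaining C8′ acetate competes; attack through the other enolate face would give the C4′ epimer. The fallback sets out from 12 and replaces the Pd π-allyl/enolate pathway by a cationic one. In(OTf)3 (10 mol %) in MeNO2/CH2Cl2 at −20 °C should ionise the C5′ acetate to the allyl cation, which the hydrogen-bonded Z-enol of the β-keto ester traps from the only face the tether allows. This comes back to the route at 13 and makes no new compound (F0).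

Step 10. The allylic C8′–O bond may be hydrogenolysed before C6′=C7′ is saturated, or C–O cleavage of the enol triflate may stay incomplete. The fallback sets out from 13 and separates deoxygenation from alkene reduction. NaBH4 (MeOH, 0 °C) reduces the C3′ ketone to the alcohol F5, PhOC(S)Cl/DMAP gives the phenyl thionocarbonate F6, and Bu3SnH/AIBN (Barton–McCombie) gives the 3′-deoxy alkene F7. Diimide (TsNHNH2, NaOAc, DME/H2O, reflux) then saturates C6′=C7′ without touching the C–O bond and comes back to the route at 15.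

**Further compounds**

F1 | step 4 | 5′-monoacetate cycloadduct (8 without the C8′ acetoxy group) | CC(C)(C)[Si](C)(C)OCC[C@@H](C)CC[C@H]1CC=C[C@H](OC(C)=O)[C@]1(C)C=O
F2 | step 4 | C8′ allylic alcohol of F1 (epimer mixture) | CC(C)(C)[Si](C)(C)OCC[C@@H](C)CC[C@H]1C(O)C=C[C@H](OC(C)=O)[C@]1(C)C=O
F3 | step 4 | 5′-acetoxy-8′-oxo enone | CC(C)(C)[Si](C)(C)OCC[C@@H](C)CC[C@H]1C(=O)C=C[C@H](OC(C)=O)[C@]1(C)C=O
F4 | step 4 | 8′β-alcohol (C8′ epimer of deacetylated 8) | CC(C)(C)[Si](C)(C)OCC[C@@H](C)CC[C@H]1[C@@H](O)C=C[C@H](OC(C)=O)[C@]1(C)C=O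
F0 | step 8 | none | none
F5 | step 10 | C3′ alcohol of 13 (epimer mixture) | CC(C)(C)[Si](C)(C)OCC[C@@H](C)CC[C@H]1[C@H](OC(C)=O)C=C[C@H]2[C@]1(C)CCC(O)[C@]2(C)C(=O)OCC[Si](C)(C)C
F6 | step 10 | C3′ O-phenyl thionocarbonate of F5 | CC(C)(C)[Si](C)(C)OCC[C@@H](C)CC[C@H]1[C@H](OC(C)=O)C=C[C@H]2[C@]1(C)CCC(OC(=S)Oc3ccccc3)[C@]2(C)C(=O)OCC[Si](C)(C)C
F7 | step 10 | TMSE (13S)-8α-acetoxy-15-(TBS-oxy)-17-nor-5β-labd-6-en-19-oate | CC(C)(C)[Si](C)(C)OCC[C@@H](C)CC[C@H]1[C@H](OC(C)=O)C=C[C@H]2[C@]1(C)CCC[C@]2(C)C(=O)OCC[Si](C)(C)C
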